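Readings and results come from a simulation for an exercise, and the scatter is random.

Late in the larch run, a closed stirred flask charged with 500 mM starting material, 200 mM reagent and 13.0 mM catalyst, the starting material falls at 1.55 mM/min between 13 min and 25 min, against 18.8 mM/min in the first minute.

common to all: catalyst 13.0 mM

| charge | starting material | reagent | time |
|---|---|---|---|
| ash | 250 mM | 200 mM |  |
| elm | 130 mM | 80.0 mM |  |
| birch | 250 mM | 300 mM |  |
| larch | 500 mM | 200 mM |  |
| cedar | 120 mM | 400 mM | 25 min |

| run | time / min | [starting material] / mM |
|---|---|---|
| ash run | 1.0 | 236.3 |
| ash run | 1.9 | 226.3 |
| ash run | 3.6 | 209.5 |
| ash run | 6.9 | 181.5 |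
| ash run | 13 | 154.4 |
| ash run | 25 | 125.7 |
| elm run | 1.0 | 127.0 |
| elm run | 1.9 | 123.3 |
| elm run | 3.6 | 119.1 |
| elm run | 6.9 | 108.4 |
| elm run | 13 | 96.7 |
| elm run | 25 | 84.3 |
| birch run | 1.0 | 233.4 |
| birch run | 1.9 | 219.1 |
| birch run | 3.6 | 194.7 |
| birch run | 6.9 | 160.1 |
| birch run | 13 | 121.8 |
| birch run | 25 | 87.9 |
| larch run | 1.0 | 481.2 |
| larch run | 1.9 | 464.9 |
| larch run | 3.6 | 440.1 |
| larch run | 6.9 | 404.0 |
| larch run | 13 | 371.0 |
| larch run | 25 | 352.4 |

(readings scatter by 1 mM)

- reaction order in [starting material] at the outset, round the charge of the ash run, defined at two percent of the starting material turned into target (one fixed amount of target, the same in the runs compared)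
- reaction order in [reagent] at the outset, round the charge of the ash run, defined at two percent of the starting material turned into target
- starting material in the cedar run at 25 min, as a share of the starting material charged
- which of these the readings show (the product reacts on with the second partner / nothing beyond the main steps / the second partner is lost in pairs / the product decays / the loaded catalyst dies)

- Overall: starting material + reagent -> target, with catalyst as catalyst.
- Constant volume, constant temperature.
- What is held in complexes is read along with the free species.
- "The second partner" is reagent.
- An order is taken over about fifteen percent of the charge, up and down.

I turn the question round and ask what the readings would show if the catalyst were dying with the target made. I divide each rate by the starting material and by the reagent that a one-to-one count leaves, and call this the pair rate. From the first minute to the last interval, the pair rate of the larch run falls by a factor of 2.89. Catalyst death tied to target leads me to expect a similar fall in the birch run, which by then has turned about as much, 145 mM against 138 mM. Yet the birch fall, a factor of 1.35, is smaller than the larch fall. So my reading of the larch tail is a spending of reagent beyond the one-to-one count; reagent is the limiting reagent there, 200 mM against 500 mM of starting material charged. Its charge over the 148 mM turned by 25 min caps the average spending at 1.36 reagent per starting material, and I take that cap as the spending in my reckoning.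

My carried quantity is the lifetime product, the pseudo-first-order lifetime of starting material times the mean reagent over the run, at this catalyst charge. The birch readings give an average lifetime of 23.9 min on an estimated mean reagent of 190 mM, so 273 M·s. If the cedar run turned its whole charge, its mean reagent would be 319 mM, which gives 1.75 lifetimes in 25 min and, as my estimate, 17.4% of the starting material left.

The forecast differs from my figure: it gives 27% for the cedar run, orders of 0.6 in starting material and 0.6 in reagent, and the verdict that the loaded catalyst dies, saying “Turnover-linked catalyst death fits best”.

The cedar run gives 11.3%, with orders of 0.76 in starting material and 0.82 in reagent, and the readings show that the product reacts on with the second partner.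

    catalyst + starting material ⇌ catalyst-substrate complex (21.18 /M/min, 9.240 /min)
    catalyst-substrate complex + reagent → target + catalyst (17.94 /M/min)
    target + reagent → side product (0.6000 /M/min)

Leaving out the loss of target and reagent to side product moves the readings by 11 scatter units, root mean square. The cedar share left at 25 min amounts to 2.18 lifetimes. In the ash run, the lifetime product on an estimated mean reagent of 116 mM counts 0.637 lifetimes by 25 min, and the readings there show 0.688.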